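The runs were generated by integration for substances that don't exist; scatter was added.

Between 0.500 h and 2.00 h of the dawn run, target fell from 46.0% to 33.4% while cross product stayed near 10.1%, and I carried that fall into the new flasks.

| flask | starting material | partner | second substrate | temperature | remark | time |
|---|---|---|---|---|---|---|
| autumn | 0.20 M | 0.30 M | 0.040 M | 85 °C | run made earlier |  |
| dawn | 0.20 M | 0.20 M | 0.040 M | 100 °C | run made earlier |  |
| spring | 0.20 M | 0.45 M | 0.040 M | 85 °C | run made earlier |  |
| noon | 0.30 M | 0.30 M | 0.040 M | 100 °C | run made earlier |  |
| oak | 0.20 M (fed, over 4.0 h) | 0.300 M | 0.0400 M |  | the addition at 60 °C, then warmed to 100 °C; the feed brings no volume worth counting | 6.0 h |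
| birch | 0.20 M | 0.300 M | 0.0400 M (fed, over 4.0 h) | 100 °C | all else is in the flask from the start; the feed brings no volume worth counting | 6.0 h |
| cedar | 0.20 M | 0.300 M | 0.0400 M |  | everything together at the start at 60 °C, warmed to 100 °C at 4.0 h | 6.0 h |
| ash | 0.20 M | 0.300 M | 0.0400 M | 100 °C | everything together at the start | 6.0 h |
| maple | 0.20 M (fed, over 4.0 h) | 0.300 M | 0.0400 M | 100 °C | all else is in the flask from the start; the feed brings no volume worth counting | 6.0 h |

| run | time / h | cross product / % | target / % |
|---|---|---|---|
| autumn | 1.33 | 8.0 | 75.4 |
| autumn | 3.00 | 9.0 | 74.5 |
| autumn | 4.00 | 8.2 | 74.4 |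
| autumn | 6.00 | 8.5 | 74.6 |
| autumn | 8.00 | 8.8 | 74.1 |
| dawn | 0.500 | 9.6 | 46.0 |
| dawn | 1.00 | 10.4 | 40.8 |
| dawn | 2.00 | 10.7 | 33.4 |
| dawn | 4.00 | 9.7 | 27.3 |
| dawn | 8.00 | 10.1 | 24.2 |
| spring | 1.00 | 6.4 | 88.2 |
| spring | 2.00 | 5.4 | 87.5 |
| spring | 4.00 | 6.1 | 89.1 |
| spring | 8.00 | 5.2 | 88.2 |
| spring | 15.0 | 7.3 | 86.5 |
| noon | 0.667 | 6.3 | 49.1 |
| noon | 2.00 | 6.2 | 39.9 |
| noon | 3.00 | 7.3 | 38.0 |
| noon | 5.00 | 5.8 | 36.5 |
| noon | 8.00 | 7.5 | 35.2 |

(scatter of a reading: 0.5 percentage points)

- percentages count the starting material that a species holds: one side product counts as two
- candidate steps: starting material + partner -> target; partner -> decomposed reagent; second substrate + partner -> second product; starting material -> decomposition product; starting material + target -> side product; starting material + second substrate -> cross product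

- which flask leads in amount of cross product, in percent of the starting material charged ("all alike" within 1.5 percentage points) (oak / birch / cedar / ash / maple / all alike)
- how much cross product is there at the end, in percent of the starting material charged: oak
- how much cross product is there at the end, in percent of the starting material charged: birch
- how much cross product is there at the end, in percent of the starting material charged: cedar
- how much cross product is there at the end, in percent of the starting material charged: ash
- how much cross product is there at the end, in percent of the starting material charged: maple

I built birch up one process at a time. With the main step alone, partner stands in excess, starting material is the limiting reagent, and the fed second substrate finds none of it, so cross product stays at nothing.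

Next I added the decay of partner, which strands starting material. Each side product takes one target and one starting material, so their difference holds, and I took dawn's last target reading as that difference. The balance then gave about 32.9% of the charge stranded in dawn, or 0.0657 M. I used that share for birch too, as a rough figure for its target, although birch holds more partner than dawn.

Last came the side step. In dawn, target averaged 39.7% over that interval and stranded starting material 15.5%, and the fall gave a lifetime of 1.85 h. This decay is pseudo-first-order in starting material, so the lifetime goes inversely with target. With target near 0.134 M in birch, the lifetime of stranded starting material, meaning its amount divided by its rate of loss to target, came to 1.09 h. The feed of 0.0100 M h⁻¹ delivers 0.0109 M in that time, so I expected about 5.45% cross product in birch.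

The forecast named birch as leader, with oak 2.2%, birch 15%, cedar 7.6%, ash 8.1% and maple 0.6%. Its ground for birch was “substrate fed after partner dies meets only stranded starting material”. My birch figure was lower than its figure.

The flasks gave oak 2.83%, birch 4.25%, cedar 11.4%, ash 7.43% and maple 0.145%, so cedar led.

    starting material + partner → target (k = 1.25 L mol⁻¹ min⁻¹, Ea = 68.0 kJ mol⁻¹)
    partner → decomposed reagent (k = 0.0879 min⁻¹, Ea = 115 kJ mol⁻¹)
    second substrate + partner → second product (k = 2.19 L mol⁻¹ min⁻¹, Ea = 83.0 kJ mol⁻¹)
    starting material → decomposition product (k = 1.18 × 10⁻⁵ min⁻¹, Ea = 123 kJ mol⁻¹)
    starting material + target → side product (k = 0.109 L mol⁻¹ min⁻¹, Ea = 75.0 kJ mol⁻¹)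
    starting material + second substrate → cross product (k = 1.89 L mol⁻¹ min⁻¹, Ea = 55.0 kJ mol⁻¹)
    (constants at 100 °C)

Birch ended with 0% of its starting material and 75% of its second substrate unused. Side product stood at 27.8%, which is 13.9% of the charge as starting material taken up beside target, against 4.25% as cross product. With birch's final target of 68.0%, the lifetime reads 1.08 h, and the feed in that time amounts to 5.39% of the charge, above the flask's figure.

In a neighbour flask, which is maple with 0.075 M of partner, target ended at 0.0154%, so the lifetime is 4750 h, far beyond the 6.0 h of the run. The computed neighbour flask gives 6.88% of cross product, with 90.0% of starting material left.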